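**Retrosynthetic overview**
1. Target ⇐ (NaClO2; SeO2 then MnO2) the elemanolide that still carries an isopropenyl group on C5: the acrylic acid is unveiled last.
2. Enabling feature (elemane locants): the vinyl group C1=C2 on quaternary C10 and the propenyl unit C4=C3 on the neighbouring ring carbon C5 make C2=C1–C10–C5–C4=C3 a hexa-1,5-diene that spans the C5–C10 bond of the cyclohexane (C5–C10), the retron of the germacranolide → elemanolide Cope reorganisation.
3. Key disconnection: C5–C10 with double allylic transposition, back to an acyclic (E,E)-bis(allylic methyl carbonate) on the trans γ-lactone. In the forward sense palladium temporarily bridges C2 and C3 (the bond a germacranolide would hold) and is expelled as the cyclohexane closes.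
4. Bis-carbonate ⇐ C6 arm by Wittig/Luche from a C5 aldehyde; C7 arm by Brown isoprenylation of a C8 aldehyde (sets C8) and nickel-catalysed 1,4-hydroboration (sets the E alkene); methylene lactone by Mannich/elimination; angelate by Yamaguchi esterification; lactone core from (S)-5-(hydroxymethyl)butenolide and a vinyl cuprate (C6/C7 trans).
5. Ring order: γ-lactone first (chiral pool), cyclohexane last (key step).

Key step: step 15

Remark: elemane locants are used for all compounds (C10 = ring carbon with CH3 (C14) and the vinyl group C1=C2; C5 = ring CH with the C4(=C3H2)–C15 unit; C6 = ring CH–O of the lactone; C7 = ring CH with C11(=C13H2)–C12(=O); C8 = ring CH–O-angeloyl; C9 = ring CH2), and (+)-B-methoxydiisopinocampheylborane is the reagent derived from (−)-α-pinene.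

Step 1
Reactants: 1 (S)-5-(hydroxymethyl)furan-2(5H)-one
Product: 2 (S)-5-[(tert-butyldimethylsilyloxy)methyl]furan-2(5H)-one
Conditions: t-BuMe2SiCl, imidazole, DMF, 0 °C → rt
Reagents that add atoms: tert-butyl(chloro)dimethylsilane, CC(C)(C)[Si](C)(C)Cl
Why: Silyl ether protection of the primary alcohol; the C6 stereocentre of the chiral-pool butenolide is not touched.

Step 2
Reactants: 2 (S)-5-[(tert-butyldimethylsilyloxy)methyl]furan-2(5H)-one; 3 vinylmagnesium bromide
Product: 4 (4R,5S)-5-[(tert-butyldimethylsilyloxy)methyl]-4-vinyldihydrofuran-2(3H)-one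
Conditions: 3, CuBr·SMe2 (10 mol%), THF, −78 → −40 °C; aq NH4Cl
Reagents that add atoms: none
Why: Copper-catalysed conjugate addition of the Grignard reagent to the butenolide; the vinyl group should enter anti to the C6 silyloxymethyl group and so set C7 (trans lactone).

Step 3
Reactants: 4 (4R,5S)-5-[(tert-butyldimethylsilyloxy)methyl]-4-vinyldihydrofuran-2(3H)-one
Product: 6 (2S,3S)-2-[(tert-butyldimethylsilyloxy)methyl]-5-oxotetrahydrofuran-3-carbaldehyde, via ozonide 5 (not isolated)
Conditions: O3, CH2Cl2, −78 °C; Me2S, −78 °C → rt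
Reagents that add atoms: ozone, [O-][O+]=O
Why: Ozonolysis with reductive work-up cleaves the only C=C to the C8 aldehyde; C7 stays trans, the more stable arrangement.

Step 4
Reactants: 6 (2S,3S)-2-[(tert-butyldimethylsilyloxy)methyl]-5-oxotetrahydrofuran-3-carbaldehyde; 7 isoprene
Product: 9 (4R,5S)-5-[(tert-butyldimethylsilyloxy)methyl]-4-[(1R)-1-hydroxy-3-methylidenepent-4-enyl]dihydrofuran-2(3H)-one, via isoprenylborane 8 (not isolated)
Conditions: 7, potassium 2,2,6,6-tetramethylpiperidide, THF, −78 °C; (+)-B-methoxydiisopinocampheylborane; BF3·OEt2; then 6, −78 °C; H2O2, aq NaHCO3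
Reagents that add atoms: none
Why: Brown allylboration (asymmetric isoprenylation) through a closed chair transition state; the isopinocampheyl groups derived from (−)-α-pinene should direct the 2-methylidenebut-3-enyl group to the aldehyde face that gives (8R), and the aldehyde reacts in preference to the lactone.

Step 5
Reactants: 9 (4R,5S)-5-[(tert-butyldimethylsilyloxy)methyl]-4-[(1R)-1-hydroxy-3-methylidenepent-4-enyl]dihydrofuran-2(3H)-one
Product: 10 triethylsilyl ether of 9 (C8–OSiEt3)
Conditions: Et3SiCl, imidazole, CH2Cl2, 0 °C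
Reagents that add atoms: chlorotriethylsilane, CC[Si](Cl)(CC)CC
Why: Silylation of the C8 hydroxyl blocks migration of the lactone acyl group to O8 and frees the lactone for the later enolate chemistry.

Step 6
Reactants: 10 triethylsilyl ether of 9
Product: 12 (E)-allylic alcohol of 10 (diene converted into CH2–C(CH3)=CH–CH2OH), via allylboronate 11 (not isolated)
Conditions: Ni(cod)2 (5 mol%), PCy3 (5 mol%), pinacolborane, toluene, rt; then H2O2, aq NaHCO3, THF, 0 °C
Reagents that add atoms: hydrogen peroxide, OO
Why: Nickel-catalysed 1,4-hydroboration of the 2-substituted 1,3-diene should deliver H to C14 and boron to C2 across the s-cis-bound diene, so that C14 and C2 end up cis and C9 trans to C2 (E), and oxidation of the C–B bond gives the primary allylic alcohol without allylic shift.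

Step 7
Reactants: 12 (E)-allylic alcohol of 10
Product: 13 methyl carbonate of 12 (C2–OCO2CH3)
Conditions: ClCO2Me, pyridine, CH2Cl2, 0 °C
Reagents that add atoms: methyl chloroformate, COC(=O)Cl
Why: Acylation of the primary allylic alcohol to its methyl carbonate, which serves as protecting group until the key step and as leaving group in it.

Step 8
Reactants: 13 methyl carbonate of 12; 14 N,N-dimethylmethyleneiminium iodide (Eschenmoser's salt)
Product: 17 α-methylene lactone of 13 (C11=C13H2), via Mannich base 15 (not isolated), via methiodide 16 (not isolated)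
Conditions: LiN(SiMe3)2, THF, −78 °C; 14, −78 °C → rt; MeI, MeOH, rt; aq NaHCO3, CH2Cl2
Reagents that add atoms: none
Why: Mannich reaction of the lactone lithium enolate with Eschenmoser's salt, N-methylation and Hofmann-type elimination install the exocyclic methylene; the carbonate has no acidic hydrogen and C7 and C8 are not affected.

Step 9
Reactants: 17 α-methylene lactone of 13
Product: 18 diol (17 without both silyl groups; C5–OH and C8–OH)
Conditions: HF·pyridine, THF, 0 °C → rt
Reagents that add atoms: none
Why: Fluoride-mediated desilylation under non-basic conditions removes both silyl ethers and spares the carbonate and the methylene lactone.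

Step 10
Reactants: 18 diol
Product: 19 aldehyde (18 with C5 as CHO)
Conditions: TEMPO (10 mol%), PhI(OAc)2, CH2Cl2, rt
Reagents that add atoms: none
Why: Oxoammonium (TEMPO) oxidation is selective for the primary C5 alcohol over the hindered secondary C8 alcohol.

Step 11
Reactants: 19 aldehyde; 20 2-(triphenylphosphoranylidene)propanal
Product: 21 (E)-enal (19 extended to C6–CH=C(CH3)–CHO)
Conditions: 20, CH2Cl2, rt → 40 °C
Reagents that add atoms: none
Why: Wittig olefination with the stabilised formyl ylide should give the E trisubstituted enal (C6 trans to the formyl carbon C3) and react with the saturated aldehyde only.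

Step 12
Reactants: 21 (E)-enal; 22 angelic acid
Product: 24 C8 angelate of 21, via mixed anhydride 23 (not isolated)
Conditions: 22, 2,4,6-trichlorobenzoyl chloride, Et3N, toluene, rt; then 21, 75 °C
Reagents that add atoms: none
Why: Yamaguchi esterification through the mixed anhydride, run without a nucleophilic catalyst so that the Z geometry of the angelate is kept; C8 is acylated with retention.

Step 13
Reactants: 24 C8 angelate of 21
Product: 25 allylic alcohol (24 with C3 as CH2OH)
Conditions: NaBH4, CeCl3·7H2O, MeOH, −78 °C
Reagents that add atoms: none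
Why: Luche reduction gives 1,2-reduction of the enal only and leaves the methylene lactone, the angelate and the carbonate.

Step 14
Reactants: 25 allylic alcohol
Product: 26 bis(methyl carbonate) of 25 (carbonates at C2 and C3)
Conditions: ClCO2Me, pyridine, CH2Cl2, 0 °C
Reagents that add atoms: methyl chloroformate, COC(=O)Cl
Why: Carbonate formation at the second primary allylic alcohol completes the acyclic (E,E)-bis(allylic) precursor.

Step 15
Reactants: 26 bis(methyl carbonate)
Product: 28 8β-angeloyloxyelema-1,3,11(13)-trien-12,6α-olide (target with CH3 in place of CO2H), via allylboronate 27 (not isolated)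
Conditions: Pd2(dba)3 (5 mol%), 1,2-bis(diphenylphosphino)benzene (12 mol%), bis(pinacolato)diboron (1.05 equiv, slow addition), THF (0.005 M), 50 °C
Reagents that add atoms: none
Why: Proposed new method: zerovalent palladium ionises a primary carbonate (shown for C2), the methoxide released activates bis(pinacolato)diboron and the π-allyl is borylated to (E)-allylboronate 27 (Miyaura borylation of an allylic carbonate); ionisation of the C3 carbonate then gives a syn-π-allyl that takes up the allyl group of 27 by intramolecular transmetallation, and the resulting bis(η1-allyl)palladium, in effect a germacranolide in which palladium stands for the C2–C3 bond, should undergo 3,3'-reductive elimination that joins C5 to C10 and shifts the double bonds to C1=C2 and C3=C4. The closest known reaction types are the intermolecular palladium-catalysed allyl–allyl cross-coupling of γ,γ-disubstituted allylboronates with allylic carbonates, which with small-bite-angle diphosphines gives branched 1,5-dienes with vicinal quaternary and tertiary centres, and the thermal Cope rearrangement of (1(10)E,4E)-germacranolides to elemanolides. The cyclohexane (C5–C10) closes in a 6-exo mode with respect to both allyl units, through a chair-like transition state fused to the chair-like seven-membered palladacycle (a trans-decalin-like array). C5 is controlled by the trans-fused lactone, which fixes the chair with C6–O and C7–C11 equatorial so that the C4 unit must be equatorial and H5 anti to H6; C10 is controlled by the E geometry of the C1=C10 allyl unit, which keeps C9 equatorial in the array and so puts CH3 axial (syn to O8) and vinyl equatorial. The step needs 3,3'-coupling in preference to 1,1'-coupling (ten-membered ring) or 1,3'-coupling (eight-membered rings), which ring size and the small-bite-angle ligand should secure, retention of both E allyl geometries, which the primary carbonates and the fast intramolecular capture should secure, and ionisation of the carbonates rather than of the allylic lactone C6–O bond, which the better leaving group at the primary positions should secure.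

Step 16
Reactants: 28 8β-angeloyloxyelema-1,3,11(13)-trien-12,6α-olide
Product: 30 15-aldehyde of 28 (C5–C(=CH2)–CHO), via allylic alcohol 29 (not isolated)
Conditions: SeO2 (0.3 equiv), t-BuOOH, CH2Cl2, rt; then MnO2, CH2Cl2, rt
Reagents that add atoms: tert-butyl hydroperoxide, CC(C)(C)OO
Why: Allylic oxidation with selenium dioxide (ene reaction, then 2,3-sigmatropic shift) should attack the only electron-rich alkene that has allylic hydrogens, the isopropenyl group, at its methyl, and MnO2 takes the allylic alcohol on to the 2-substituted acrolein.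

Step 17
Reactants: 30 15-aldehyde of 28
Product: 31 (5R,6R,7R,8R,10S)-8-[(Z)-2-methylbut-2-enoyloxy]elema-1,3,11(13)-trien-15-oic acid 12,6-lactone (CNP0256928.2)
Conditions: NaClO2, NaH2PO4, 2-methylbut-2-ene, t-BuOH/H2O, 0 °C → rt
Reagents that add atoms: sodium chlorite, [Na+].[O-]Cl=O
Why: Pinnick oxidation converts the enal into the acrylic acid without touching the alkenes, the lactone or the angelate; no stereocentre is involved.

**Compound list**
1 | (S)-5-(hydroxymethyl)furan-2(5H)-one | C1=CC(=O)O[C@@H]1CO | starting material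
2 | (S)-5-[(tert-butyldimethylsilyloxy)methyl]furan-2(5H)-one | C1=CC(=O)O[C@@H]1CO[Si](C)(C)C(C)(C)C | intermediate
3 | vinylmagnesium bromide | C=C[Mg]Br | starting material
4 | (4R,5S)-5-[(tert-butyldimethylsilyloxy)methyl]-4-vinyldihydrofuran-2(3H)-one (4,5-trans) | C=C[C@H]1CC(=O)O[C@@H]1CO[Si](C)(C)C(C)(C)C | intermediate
5 | 1,2,4-trioxolane (ozonide) of the vinyl group of 4, epimers at the ring carbon | C1OOC(O1)[C@H]1CC(=O)O[C@@H]1CO[Si](C)(C)C(C)(C)C | intermediate
6 | (2S,3S)-2-[(tert-butyldimethylsilyloxy)methyl]-5-oxotetrahydrofuran-3-carbaldehyde (2,3-trans) | O=C[C@H]1CC(=O)O[C@@H]1CO[Si](C)(C)C(C)(C)C | intermediate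
7 | isoprene (2-methylbuta-1,3-diene) | C=CC(C)=C | starting material
8 | B-(2-methylidenebut-3-enyl)diisopinocampheylborane, isopinocampheyl groups from (−)-α-pinene | C=CC(=C)CB([C@H]1C[C@H]2C[C@@H]([C@@H]1C)C2(C)C)[C@H]1C[C@H]2C[C@@H]([C@@H]1C)C2(C)C | intermediate
9 | (4R,5S)-5-[(tert-butyldimethylsilyloxy)methyl]-4-[(1R)-1-hydroxy-3-methylidenepent-4-enyl]dihydrofuran-2(3H)-one | C=CC(=C)C[C@@H](O)[C@H]1CC(=O)O[C@@H]1CO[Si](C)(C)C(C)(C)C | intermediate
10 | triethylsilyl ether of 9 (C8–OSiEt3; stereocentres as in 9) | C=CC(=C)C[C@@H](O[Si](CC)(CC)CC)[C@H]1CC(=O)O[C@@H]1CO[Si](C)(C)C(C)(C)C | intermediate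
11 | pinacol (E)-allylboronate: 10 with the diene converted into CH2–C(CH3)=CH–CH2–B(pin), C9 trans to C2 | CC1(C)OB(C/C=C(\C)C[C@@H](O[Si](CC)(CC)CC)[C@H]2CC(=O)O[C@@H]2CO[Si](C)(C)C(C)(C)C)OC1(C)C | intermediate
12 | (E)-allylic alcohol: 10 with the diene converted into CH2–C(CH3)=CH–CH2OH | OC/C=C(\C)C[C@@H](O[Si](CC)(CC)CC)[C@H]1CC(=O)O[C@@H]1CO[Si](C)(C)C(C)(C)C | intermediate
13 | methyl carbonate of 12 (C2–OCO2CH3) | COC(=O)OC/C=C(\C)C[C@@H](O[Si](CC)(CC)CC)[C@H]1CC(=O)O[C@@H]1CO[Si](C)(C)C(C)(C)C | intermediate
14 | N,N-dimethylmethyleneiminium iodide (Eschenmoser's salt) | C[N+](C)=C.[I-] | starting material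
15 | Mannich base: 13 with CH2N(CH3)2 on C11 (epimers at C11) | COC(=O)OC/C=C(\C)C[C@@H](O[Si](CC)(CC)CC)[C@H]1C(CN(C)C)C(=O)O[C@@H]1CO[Si](C)(C)C(C)(C)C | intermediate
16 | trimethylammonium iodide of 15 | COC(=O)OC/C=C(\C)C[C@@H](O[Si](CC)(CC)CC)[C@H]1C(C[N+](C)(C)C)C(=O)O[C@@H]1CO[Si](C)(C)C(C)(C)C.[I-] | intermediate
17 | α-methylene lactone: 13 with C11=C13H2 | COC(=O)OC/C=C(\C)C[C@@H](O[Si](CC)(CC)CC)[C@H]1C(=C)C(=O)O[C@@H]1CO[Si](C)(C)C(C)(C)C | intermediate
18 | diol: 17 with free C5–OH and C8–OH | COC(=O)OC/C=C(\C)C[C@@H](O)[C@H]1C(=C)C(=O)O[C@@H]1CO | intermediate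
19 | aldehyde: 18 with C5 as CHO | COC(=O)OC/C=C(\C)C[C@@H](O)[C@H]1C(=C)C(=O)O[C@@H]1C=O | intermediate
20 | 2-(triphenylphosphoranylidene)propanal | CC(C=O)=P(c1ccccc1)(c1ccccc1)c1ccccc1 | starting material
21 | (E)-enal: C6–CH=C(CH3)–CHO, C6 trans to CHO; C8–OH free | COC(=O)OC/C=C(\C)C[C@@H](O)[C@H]1C(=C)C(=O)O[C@@H]1/C=C(\C)C=O | intermediate
22 | angelic acid, (Z)-2-methylbut-2-enoic acid | C/C=C(/C)C(=O)O | starting material
23 | angelic 2,4,6-trichlorobenzoic anhydride | C/C=C(/C)C(=O)OC(=O)c1c(Cl)cc(Cl)cc1Cl | intermediate
24 | C8 angelate of 21 | COC(=O)OC/C=C(\C)C[C@@H](OC(=O)/C(C)=C\C)[C@H]1C(=C)C(=O)O[C@@H]1/C=C(\C)C=O | intermediate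
25 | allylic alcohol: 24 with C3 as CH2OH | COC(=O)OC/C=C(\C)C[C@@H](OC(=O)/C(C)=C\C)[C@H]1C(=C)C(=O)O[C@@H]1/C=C(\C)CO | intermediate
26 | bis(methyl carbonate): 25 with C3–OCO2CH3; both trisubstituted alkenes E | COC(=O)OC/C=C(\C)C[C@@H](OC(=O)/C(C)=C\C)[C@H]1C(=C)C(=O)O[C@@H]1/C=C(\C)COC(=O)OC | intermediate
27 | allylboronate: 26 with B(pin) in place of the C2 carbonate | CC1(C)OB(C/C=C(\C)C[C@@H](OC(=O)/C(C)=C\C)[C@H]2C(=C)C(=O)O[C@@H]2/C=C(\C)COC(=O)OC)OC1(C)C | intermediate
28 | 8β-angeloyloxyelema-1,3,11(13)-trien-12,6α-olide (all stereocentres as in the target; CH3 for CO2H) | C=C[C@]1(C)C[C@@H](OC(=O)/C(C)=C\C)[C@H]2C(=C)C(=O)O[C@@H]2[C@H]1C(=C)C | intermediate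
29 | 15-hydroxy derivative of 28 (C5–C(=CH2)–CH2OH) | C=C[C@]1(C)C[C@@H](OC(=O)/C(C)=C\C)[C@H]2C(=C)C(=O)O[C@@H]2[C@H]1C(=C)CO | intermediate
30 | 15-aldehyde of 28 (C5–C(=CH2)–CHO) | C=C[C@]1(C)C[C@@H](OC(=O)/C(C)=C\C)[C@H]2C(=C)C(=O)O[C@@H]2[C@H]1C(=C)C=O | intermediate
31 | (5R,6R,7R,8R,10S)-8-[(Z)-2-methylbut-2-enoyloxy]elema-1,3,11(13)-trien-15-oic acid 12,6-lactone (CNP0256928.2) | C=C[C@]1(C)C[C@@H](OC(=O)/C(C)=C\C)[C@H]2C(=C)C(=O)O[C@@H]2[C@H]1C(=C)C(=O)O | target

**Step count and risks**
Total step count: 17. Longest linear sequence: 17 steps (1 → 31); 3, 7, 14, 20 and 22 are commercial building blocks.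

Steps most likely to fail:

1. Step 15 (the labelled step). The bis(allyl)palladium may collapse by head-to-head coupling, β-hydride loss or protodeboronation instead of 3,3'-reductive elimination, and scrambling of an allyl geometry would erode the C5/C10 diastereocontrol. The fallback is the thermal route through the real ten-membered ring, with known reaction types only. It sets out from alcohol 25: Appel bromination (CBr4, PPh3, CH2Cl2, 0 °C) gives the allylic bromide F1. Slow addition of F1 to Ni(cod)2 in DMF at high dilution should effect the nickel-mediated reductive coupling of the two primary allylic termini (C2–C3) to the germacranolide (1(10)E,4E)-8β-angeloyloxycostunolide F2. Heating F2 (toluene, sealed tube, about 160 °C) should trigger the Cope rearrangement through the chair–chair transition state that the trans lactone enforces, form C5–C10 and cleave C2–C3 again; the extent of this rearrangement is an equilibrium question, so recovered F2 would be recycled. The fallback rejoins the route at 28.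

2. Step 4. The chiral reagent may be mismatched with the resident C6/C7 stereocentres, which would show as poor facial selectivity in the allyl transfer. The fallback sets out from aldehyde 6: an indium-mediated Barbier reaction with 2-(bromomethyl)buta-1,3-diene (In, THF/H2O) gives the C8-epimeric alcohols F3, Dess–Martin oxidation gives the ketone F4, and Corey–Bakshi–Shibata reduction ((S)-2-methyl-CBS-oxazaborolidine, BH3·SMe2, −30 °C) should set C8 by catalyst control. It rejoins the route at 9.

3. Step 16. The ene attack of the selenium reagent may also remove the tertiary allylic hydrogen on C5 or stop at partial conversion, so that the oxidation loses its site selectivity. The fallback sets out from 28: ene-type chlorination of the isopropenyl group with hypochlorous acid (NaOCl, AcOH, CH2Cl2/H2O, 0 °C) gives the allylic chloride F5, and Ganem oxidation (N-methylmorpholine N-oxide, MeCN, rt) converts the chloride into the enal. It rejoins the route at 30.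

Further compounds
F1 | step 15 | allylic bromide: 25 with Br in place of the C3 hydroxyl | COC(=O)OC/C=C(\C)C[C@@H](OC(=O)/C(C)=C\C)[C@H]1C(=C)C(=O)O[C@@H]1/C=C(\C)CBr
F2 | step 15 | (1(10)E,4E)-8β-angeloyloxygermacra-1(10),4,11(13)-trien-12,6α-olide (8β-angeloyloxycostunolide) | C1C/C=C(\C)C[C@@H](OC(=O)/C(C)=C\C)[C@H]2C(=C)C(=O)O[C@@H]2/C=C1\C
F3 | step 4 | alcohol 9 as a mixture of C8 epimers | C=CC(=C)CC(O)[C@H]1CC(=O)O[C@@H]1CO[Si](C)(C)C(C)(C)C
F4 | step 4 | C8 ketone: (4S,5S)-5-[(tert-butyldimethylsilyloxy)methyl]-4-(3-methylidenepent-4-enoyl)dihydrofuran-2(3H)-one | C=CC(=C)CC(=O)[C@H]1CC(=O)O[C@@H]1CO[Si](C)(C)C(C)(C)C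
F5 | step 16 | allylic chloride: 28 with CH2Cl in place of the C15 methyl | C=C[C@]1(C)C[C@@H](OC(=O)/C(C)=C\C)[C@H]2C(=C)C(=O)O[C@@H]2[C@H]1C(=C)CCl
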